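The molecule is cut at the C8–O4' aryl ether bond, with C7 raised to the ketone level. Both halves then derive from one phenol, 4-propenylsyringol: ring B is used as such, ring A as its α-bromoketone. The plan exploits the C8–H bond, which lies between the C7 carbonyl on ring A and the O4' aryloxy oxygen of ring B and is therefore base-labile. Asymmetric transfer hydrogenation of the racemic α-aryloxy propiophenone under racemising conditions funnels both C8 epimers into one threo alcohol, fixing C7 and C8 in a single operation. A Mitsunobu inversion at C7 and ester methanolysis then give the erythro-(7R,8S) target.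

Key step: step 6

Remark: neolignan numbering is used (ring A = C1–C6 bearing C7, C8 and the C9 methyl; ring B = C1'–C6' bound through O4'); the route is written for the predicted threo outcome of step 6, and if the reduction proved erythro-selective the (S,S)-catalyst would take 6 directly to 9.

Step 1
Reactants: 1 4-allyl-2,6-dimethoxyphenol (methoxyeugenol)
Product: 2 (E)-2,6-dimethoxy-4-(prop-1-en-1-yl)phenol
Conditions: RuCl2(PPh3)3 (1 mol %), EtOH, reflux, N2; AgNO3-doped silica chromatography (or crystallisation) for the portion used in step 5, Z-containing fractions go to step 2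
Reagents that add atoms: none
Why: Metal-hydride alkene isomerisation (reversible hydroruthenation and β-hydride elimination) moves the double bond into conjugation with the arene under thermodynamic control, which favours the E-styrene, and unlike strong-base methods it is not slowed by phenoxide formation.

Step 2
Reactants: 2 (E)-2,6-dimethoxy-4-(prop-1-en-1-yl)phenol
Product: 3 (E)-2,6-dimethoxy-4-(prop-1-en-1-yl)phenyl pivalate
Conditions: PivCl, Et3N, DMAP (cat.), CH2Cl2, 0 °C to rt
Reagents that add atoms: pivaloyl chloride CC(C)(C)C(=O)Cl
Why: DMAP-catalysed O-acylation masks the phenol towards NBS and oxidants, and the bulky, electron-withdrawing pivalate resists acyl transfer to phenoxide in step 5 and damps the donor power of ring A, which later raises C8–H acidity and disfavours benzylic ionisation.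

Step 3
Reactants: 3 (E)-2,6-dimethoxy-4-(prop-1-en-1-yl)phenyl pivalate
Product: 4 racemic 4-(2-bromo-1-hydroxypropyl)-2,6-dimethoxyphenyl pivalate (OH on benzylic C7, Br on C8)
Conditions: NBS (1.05 equiv), acetone–H2O 4:1, 0 °C, dark
Reagents that add atoms: N-bromosuccinimide O=C1CCC(=O)N1Br; water O
Why: In this electrophilic halohydrin formation the bromonium ion of the styrene is opened by water at the benzylic carbon (Markovnikov sense), so bromine ends on C8, and the relative configuration is irrelevant because C7 is oxidised next and C8 is later substituted and equilibrated.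

Step 4
Reactants: 4 racemic bromohydrin (used crude)
Product: 5 racemic 4-(2-bromopropanoyl)-2,6-dimethoxyphenyl pivalate
Conditions: Dess–Martin periodinane, CH2Cl2, 0 °C to rt
Reagents that add atoms: none
Why: Dess–Martin oxidation converts the secondary benzylic alcohol into the ketone under near-neutral conditions that leave the C8–Br bond, the aryl ester and the methyl ethers untouched.

Step 5
Reactants: 2 (E)-2,6-dimethoxy-4-(prop-1-en-1-yl)phenol; 5 racemic α-bromoketone
Product: 6 racemic 4-{2-[2,6-dimethoxy-4-((E)-prop-1-en-1-yl)phenoxy]propanoyl}-2,6-dimethoxyphenyl pivalate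
Conditions: K2CO3 (anhydrous), butanone, 70 °C, N2
Reagents that add atoms: none
Why: In this Williamson ether synthesis the phenoxide of 2 displaces bromide in an SN2 reaction accelerated by the adjacent carbonyl and forms the C8–O4' bond, a coupling well known for 2,6-dimethoxyphenols and α-bromopropiophenones, while the hindered pivalate resists transacylation.

Step 6
Reactants: 6 racemic α-aryloxy ketone
Product: 7 threo-(7S,8S) alcohol, 4-{(1S,2S)-2-[2,6-dimethoxy-4-((E)-prop-1-en-1-yl)phenoxy]-1-hydroxypropyl}-2,6-dimethoxyphenyl pivalate
Conditions: RuCl(p-cymene)[(R,R)-TsDPEN] (2 mol %), DBU (5 equiv), HCO2H (3 equiv, slow addition), MeCN, 40 °C, N2 sweep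
Reagents that add atoms: none
Why: Excess DBU reversibly removes the C8 proton of 6, so the 8R and 8S ketones interconvert through the planar enolate, while the ruthenium hydride generated from the catalyst and formate passes its Ru–H and N–H hydrogens to the C7 carbonyl through a concerted outer-sphere six-membered transition state, and loss of CO2 makes the reduction irreversible. The closest known reaction type is the Noyori–Ikariya asymmetric transfer hydrogenation with dynamic kinetic resolution, established for benzoins (giving threo hydrobenzoins) and for acyclic α-carbamate-substituted aryl ketones of similar C–H acidity; for 6 the level and sense of diastereoselection rest on this analogy and are to be confirmed through the H7–H8 coupling constant. One C7–H bond is formed and no ring is closed. C7 is set by the ligand: a CH/π contact holds ring A under the p-cymene, so the (R,R)-diamine delivers hydride to the face that gives 7S (S because C8 outranks ring A). C8 is set by substrate–catalyst matching: the coordinatively saturated hydride cannot chelate O4', so a Felkin–Anh arrangement with the C8–O4' bond anti to the incoming hydride should make the 8S ketone the fast-reacting one and lead to the threo (7S,8S) alcohol. The step needs epimerisation to outrun reduction of the mismatched 8R ketone, which is secured by the acidifying effect of the C7 carbonyl, O4' and the ester-damped ring A, by the base-rich medium and by the slow feed of formic acid, and it needs C=O over C=C chemoselectivity, which is inherent to polar hydride/proton transfer and spares the E-propenyl group.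

Step 7
Reactants: 7 threo-(7S,8S) alcohol
Product: 8 erythro-(7R,8S) 4-nitrobenzoate, (1R,2S)-2-[2,6-dimethoxy-4-((E)-prop-1-en-1-yl)phenoxy]-1-[3,5-dimethoxy-4-(pivaloyloxy)phenyl]propyl 4-nitrobenzoate
Conditions: 4-O2NC6H4CO2H, PPh3, DIAD, toluene–THF, 0 °C to rt
Reagents that add atoms: 4-nitrobenzoic acid O=C(O)c1ccc(cc1)[N+](=O)[O-]
Why: In the Mitsunobu reaction the C7 hydroxyl is activated as an oxyphosphonium ion and displaced by 4-nitrobenzoate with SN2 inversion (7S to 7R, C8 untouched), the acidic nitrobenzoic acid being the standard partner for hindered carbinols and the ester-damped ring A together with the weakly polar solvent disfavouring ionisation.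

Step 8
Reactants: 8 erythro-(7R,8S) 4-nitrobenzoate
Product: 10 target CNP0174373.1, 4-{(1R,2S)-2-[2,6-dimethoxy-4-((E)-prop-1-en-1-yl)phenoxy]-1-hydroxypropyl}-2,6-dimethoxyphenol, via erythro carbinol pivalate 9 (not isolated)
Conditions: K2CO3, MeOH–THF, 0 °C until 8 is consumed, then rt to 40 °C; pH 7 phosphate buffer work-up
Reagents that add atoms: none
Why: Base-mediated transesterification (Zemplén-type methanolysis) breaks only acyl–oxygen bonds, so C7 and C8 keep their configuration, and the activated nitrobenzoate goes first, so the ring A phenoxide appears only when C7 carries a poor leaving group and the quinone methide channel stays closed.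

Compound list
1 | 4-allyl-2,6-dimethoxyphenol (methoxyeugenol) | C=CCc1cc(OC)c(O)c(OC)c1 | starting material
2 | (E)-2,6-dimethoxy-4-(prop-1-en-1-yl)phenol | C/C=C/c1cc(OC)c(O)c(OC)c1 | intermediate
3 | (E)-2,6-dimethoxy-4-(prop-1-en-1-yl)phenyl pivalate | C/C=C/c1cc(OC)c(OC(=O)C(C)(C)C)c(OC)c1 | intermediate
4 | racemic 4-(2-bromo-1-hydroxypropyl)-2,6-dimethoxyphenyl pivalate | CC(Br)C(O)c1cc(OC)c(OC(=O)C(C)(C)C)c(OC)c1 | intermediate
5 | racemic 4-(2-bromopropanoyl)-2,6-dimethoxyphenyl pivalate | CC(Br)C(=O)c1cc(OC)c(OC(=O)C(C)(C)C)c(OC)c1 | intermediate
6 | racemic α-aryloxy ketone (full skeleton, ring A pivalate) | C/C=C/c1cc(OC)c(OC(C)C(=O)c2cc(OC)c(OC(=O)C(C)(C)C)c(OC)c2)c(OC)c1 | intermediate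
7 | threo-(7S,8S) alcohol, ring A pivalate | C/C=C/c1cc(OC)c(O[C@@H](C)[C@@H](O)c2cc(OC)c(OC(=O)C(C)(C)C)c(OC)c2)c(OC)c1 | intermediate
8 | erythro-(7R,8S) 4-nitrobenzoate, ring A pivalate | C/C=C/c1cc(OC)c(O[C@@H](C)[C@H](OC(=O)c3ccc(cc3)[N+](=O)[O-])c2cc(OC)c(OC(=O)C(C)(C)C)c(OC)c2)c(OC)c1 | intermediate
9 | erythro-(7R,8S) alcohol, ring A pivalate | C/C=C/c1cc(OC)c(O[C@@H](C)[C@H](O)c2cc(OC)c(OC(=O)C(C)(C)C)c(OC)c2)c(OC)c1 | intermediate
10 | CNP0174373.1, erythro-(7R,8S) phenol | C/C=C/c1cc(OC)c(O[C@@H](C)[C@H](O)c2cc(OC)c(O)c(OC)c2)c(OC)c1 | target

Total step count: 8. Longest linear sequence: 8 steps (1 to 10; compound 2 is used twice).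

Steps most likely to fail

1. Step 6. Epimerisation at C8 may not keep pace with hydride transfer, or the substrate bias may fail to reinforce the catalyst. In either case the two C8 epimers are not funnelled into one diastereomer.
   - The fallback replaces catalysis by the chiral pool plus chelation control. It sets out from 2 and returns at 10.
   - Mitsunobu etherification of 2 with commercial methyl (R)-lactate (PPh3, DIAD, THF) inverts the lactate carbon and gives methyl (S)-2-[2,6-dimethoxy-4-((E)-prop-1-enyl)phenoxy]propanoate F1. MeNH(OMe)·HCl and iPrMgCl at low temperature convert it into the corresponding Weinreb amide F2.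
   - Commercial 4-bromo-2,6-dimethoxyphenol is silylated (TBSCl, imidazole) to (4-bromo-2,6-dimethoxyphenoxy)(tert-butyl)dimethylsilane F3.
   - Bromine–lithium exchange (n-BuLi, THF, −78 °C) gives the ring A aryllithium F4. Its addition to F2 gives the single-enantiomer (8S)-ketone silyl ether F5.
   - Zn(BH4)2 in Et2O at low temperature reduces F5 through the O7/O4' chelate from the face of the C8 hydrogen, giving the erythro-(7R,8S) alcohol silyl ether F6.
   - TBAF buffered with AcOH then frees the ring A phenol to give 10.

2. Step 7. The activated benzylic oxyphosphonium ion may ionise, with loss of stereospecificity at C7. It may instead eliminate towards C8, or crowding next to the aryloxy group may stall the displacement.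
   - The fallback inverts C7 by a redox sequence instead of substitution. It sets out from 7 and returns at 9.
   - Dess–Martin oxidation of 7 under neutral conditions gives the (8S)-ketone pivalate F7, the single enantiomer of 6.
   - Chelation-controlled reduction with Zn(BH4)2 (Et2O, low temperature) delivers hydride from the face of the C8 hydrogen and gives 9. Here 9 is isolated and carried through the second stage of step 8.

3. Step 3. Electrophilic bromination of the activated C2/C6 positions of ring A, or dibromide formation, may compete with halohydrin formation at the alkene.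
   - The fallback installs the ketone before any electrophilic bromine is used. It sets out from 3 and returns at 5.
   - Mukaiyama hydration (Co(acac)2 cat., PhSiH3, O2, iPrOH) places oxygen at the benzylic carbon through the benzylic radical and gives 4-(1-hydroxypropyl)-2,6-dimethoxyphenyl pivalate F8.
   - Dess–Martin oxidation gives 2,6-dimethoxy-4-propanoylphenyl pivalate F9.
   - Enol-selective bromination with CuBr2 (EtOAc–CHCl3, reflux) gives 5, ring A now being deactivated by the acyl group.

Further compounds
F1 | step 6 | methyl (S)-2-[2,6-dimethoxy-4-((E)-prop-1-enyl)phenoxy]propanoate | C/C=C/c1cc(OC)c(O[C@@H](C)C(=O)OC)c(OC)c1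
F2 | step 6 | (S)-2-[2,6-dimethoxy-4-((E)-prop-1-enyl)phenoxy]-N-methoxy-N-methylpropanamide | C/C=C/c1cc(OC)c(O[C@@H](C)C(=O)N(C)OC)c(OC)c1
F3 | step 6 | (4-bromo-2,6-dimethoxyphenoxy)(tert-butyl)dimethylsilane | COc1cc(Br)cc(OC)c1O[Si](C)(C)C(C)(C)C
F4 | step 6 | [4-(tert-butyldimethylsilyloxy)-3,5-dimethoxyphenyl]lithium | [Li]c1cc(OC)c(O[Si](C)(C)C(C)(C)C)c(OC)c1
F5 | step 6 | (8S)-α-aryloxy ketone, ring A TBS ether | C/C=C/c1cc(OC)c(O[C@@H](C)C(=O)c2cc(OC)c(O[Si](C)(C)C(C)(C)C)c(OC)c2)c(OC)c1
F6 | step 6 | erythro-(7R,8S) alcohol, ring A TBS ether | C/C=C/c1cc(OC)c(O[C@@H](C)[C@H](O)c2cc(OC)c(O[Si](C)(C)C(C)(C)C)c(OC)c2)c(OC)c1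
F7 | step 7 | (8S)-α-aryloxy ketone, ring A pivalate | C/C=C/c1cc(OC)c(O[C@@H](C)C(=O)c2cc(OC)c(OC(=O)C(C)(C)C)c(OC)c2)c(OC)c1
F8 | step 3 | 4-(1-hydroxypropyl)-2,6-dimethoxyphenyl pivalate (racemic) | CCC(O)c1cc(OC)c(OC(=O)C(C)(C)C)c(OC)c1
F9 | step 3 | 2,6-dimethoxy-4-propanoylphenyl pivalate | CCC(=O)c1cc(OC)c(OC(=O)C(C)(C)C)c(OC)c1
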